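**Retrosynthetic overview**

- Ring C of the (2S)-flavanone is cut at C3–C4 and O1–C2. This gives a salicylaldehyde that carries ring A complete (prenyl in place, MOM on the 4-OH) and a terminal arylalkyne that carries ring B with its dimethylpyran ring. The two are joined in one flask by rhodium-catalysed alkyne hydroacylation (C3–C4) and catalyst-controlled enantioselective oxa-Michael closure (O1–C2); aldehyde plus alkyne equals flavanone with no atom lost.
- Enabling feature: the salicyloyl unit O1–C8a–C4a–C4(=O) of ring A. Its ortho phenol first chelates rhodium for formyl C–H activation and then is the nucleophile for 6-endo attack on benzylic C2. The two-carbon C2–C3 bridge next to ring B matches an alkyne.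
- Aldehyde: 5-bromo-2,4-dihydroxybenzaldehyde, selective 4-O-MOM protection, linear-selective Suzuki prenylation.
- Alkyne: 4-hydroxybenzaldehyde, propargyl ether, Claisen/oxa-6π cascade to the chromene, Seyferth–Gilbert homologation.
- Ring order: the pyran ring of the chromene first (step 4), ring C in the key step (step 6); MOM removal ends the route.

Key step: step 6

Assumption: of the quinidine- and quinine-derived thioureas, the pseudo-enantiomer that delivers the 2S configuration at C2 is the one used.

**Step 1**
Reactants: 1 5-bromo-2,4-dihydroxybenzaldehyde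
Product: 2 5-bromo-2-hydroxy-4-(methoxymethoxy)benzaldehyde
Conditions: MOMCl (1.1 equiv), K2CO3 (1.5 equiv), acetone, 0 °C to rt
Reagents that add atoms: chloromethyl methyl ether (MOMCl), COCCl
Why: The 2-OH is held in a hydrogen bond to the formyl group and is the poorer nucleophile, so Williamson-type O-alkylation under mild carbonate conditions should take place at the 4-OH only (regioselective MOM protection).

**Step 2**
Reactants: 2 5-bromo-2-hydroxy-4-(methoxymethoxy)benzaldehyde; 3 4,4,5,5-tetramethyl-2-(3-methylbut-2-en-1-yl)-1,3,2-dioxaborolane (prenylboronic acid pinacol ester)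
Product: 4 2-hydroxy-4-(methoxymethoxy)-5-(3-methylbut-2-en-1-yl)benzaldehyde
Conditions: 3 (1.5 equiv), PdCl2(IPent)(3-chloropyridine) (2 mol %; IPent = 1,3-bis(2,6-di(pentan-3-yl)phenyl)imidazol-2-ylidene), KOH (aq, 5 M), THF, 65 °C
Reagents that add atoms: none
Why: Suzuki–Miyaura allylation in which the very bulky carbene ligand should disfavour the tertiary σ-allyl palladium species, so that C–C reductive elimination occurs at the primary terminus and gives the linear prenyl arene and not the reverse-prenyl isomer.

**Step 3**
Reactants: 5 4-hydroxybenzaldehyde; 6 3-chloro-3-methylbut-1-yne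
Product: 7 4-[(2-methylbut-3-yn-2-yl)oxy]benzaldehyde
Conditions: K2CO3, KI (cat.), acetone, reflux
Reagents that add atoms: none
Why: Williamson-type etherification of the phenoxide with the tertiary propargylic chloride, a standard entry to aryl 1,1-dimethylpropargyl ethers, should give the ether without C-alkylation.

**Step 4**
Reactants: 7 4-[(2-methylbut-3-yn-2-yl)oxy]benzaldehyde
Product: 9 2,2-dimethyl-2H-chromene-6-carbaldehyde, via allenylphenol 8 (not isolated)
Conditions: N,N-diethylaniline, 190 °C
Reagents that add atoms: none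
Why: Aromatic propargyl Claisen rearrangement and tautomerisation should give allenylphenol 8, whose 1,5-hydrogen shift and oxa-6π electrocyclisation close the 2,2-dimethylpyran ring; the two ortho positions are equivalent, and the step is an isomerisation in which nothing is lost.

**Step 5**
Reactants: 9 2,2-dimethyl-2H-chromene-6-carbaldehyde
Product: 10 6-ethynyl-2,2-dimethyl-2H-chromene
Conditions: dimethyl (1-diazo-2-oxopropyl)phosphonate (1.3 equiv), K2CO3 (2 equiv), MeOH, 0 °C to rt
Reagents that add atoms: dimethyl (1-diazo-2-oxopropyl)phosphonate (Ohira–Bestmann reagent), COP(=O)(OC)C(=[N+]=[N-])C(C)=O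
Why: Seyferth–Gilbert homologation in the Ohira–Bestmann form should convert the non-enolisable aryl aldehyde into the terminal alkyne under mild basic conditions that leave the chromene alkene untouched.

**Step 6**
Reactants: 4 2-hydroxy-4-(methoxymethoxy)-5-(3-methylbut-2-en-1-yl)benzaldehyde; 10 6-ethynyl-2,2-dimethyl-2H-chromene
Product: 12 (2S)-2-(2,2-dimethyl-2H-chromen-6-yl)-7-(methoxymethoxy)-6-(3-methylbut-2-en-1-yl)-2,3-dihydro-4H-chromen-4-one, via chalcone 11 (not isolated)
Conditions: [RhCl(cod)]2 (2.5 mol %), 1,1'-bis(diphenylphosphino)ferrocene (5 mol %), Na2CO3 (5 mol %), toluene, 80 °C, 10 (1.2 equiv) added slowly; then 0 °C to rt, 1-[3,5-bis(trifluoromethyl)phenyl]-3-(6'-methoxycinchonan-9-yl)thiourea (10 mol %; 9-epi-quinidine or 9-epi-quinine series, of the handedness that delivers the 2S flavanone), same flask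
Reagents that add atoms: none
Why: Proposed new method: the sodium phenoxide of 4 binds monovalent rhodium, chelation-assisted oxidative addition of the formyl C–H bond gives an acyl hydride of trivalent rhodium, syn hydrometalation of the terminal alkyne of 10 followed by C–C reductive elimination forms the C3–C4 bond and releases (E)-chalcone 11, and the bifunctional thiourea then deprotonates the 2'-OH while hydrogen-bonding the enone carbonyl, so that the phenoxide adds to the β-carbon and forms the O1–C2 bond. The closest known reaction types are the racemic one-pot alkyne hydroacylation/oxa-Michael annulation of salicylaldehydes to chroman-4-ones and the separately run cinchona-base-catalysed enantioselective cyclisation of 2'-hydroxyaryl enones; new here is the enantioselective second stage in the same flask on an unactivated chalcone. Ring C closes in a 6-endo-trig oxa-Michael addition. The C2 stereocentre is set under catalyst control, the ion pair of quinuclidinium and phenoxide held on the thiourea exposing one enantioface of the E-enone, with no substrate stereocentre involved. The step needs regioselectivity (acyl to the unsubstituted alkyne carbon, hydrogen to the aryl-bearing one), which the terminal arylalkyne secures sterically and electronically, chemoselectivity for the alkyne over the trisubstituted prenyl alkene and the hindered chromene alkene next to the quaternary carbon, which should not insert, and a slow racemic background, for which the base of the first stage is kept catalytic and the 4-OH is capped as its MOM ether so that no deactivating para-phenoxide forms. The step is an isomerising addition in which every atom of 4 and 10 ends up in 12.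

**Step 7**
Reactants: 12 (2S)-2-(2,2-dimethyl-2H-chromen-6-yl)-7-(methoxymethoxy)-6-(3-methylbut-2-en-1-yl)-2,3-dihydro-4H-chromen-4-one
Product: 13 Dinklagin A, (2S)-2-(2,2-dimethyl-2H-chromen-6-yl)-7-hydroxy-6-(3-methylbut-2-en-1-yl)-2,3-dihydro-4H-chromen-4-one
Conditions: HCl (1.25 M in MeOH), 0 °C to rt
Reagents that add atoms: none
Why: Acid-catalysed acetal exchange with methanol (MOM cleavage) should free the 7-OH under conditions too mild for ring opening at C2 or for acid-induced cyclisation of the prenyl group onto the new phenol, so the 2S centre is carried through unchanged.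

**Compound list**

1 | 5-bromo-2,4-dihydroxybenzaldehyde | O=Cc1cc(Br)c(O)cc1O | starting material
2 | 5-bromo-2-hydroxy-4-(methoxymethoxy)benzaldehyde | O=Cc1cc(Br)c(OCOC)cc1O | intermediate
3 | 4,4,5,5-tetramethyl-2-(3-methylbut-2-en-1-yl)-1,3,2-dioxaborolane | CC(C)=CCB1OC(C)(C)C(C)(C)O1 | starting material
4 | 2-hydroxy-4-(methoxymethoxy)-5-(3-methylbut-2-en-1-yl)benzaldehyde | O=Cc1cc(CC=C(C)C)c(OCOC)cc1O | intermediate
5 | 4-hydroxybenzaldehyde | O=Cc1ccc(O)cc1 | starting material
6 | 3-chloro-3-methylbut-1-yne | C#CC(C)(C)Cl | starting material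
7 | 4-[(2-methylbut-3-yn-2-yl)oxy]benzaldehyde | O=Cc1ccc(OC(C)(C)C#C)cc1 | intermediate
8 | 4-hydroxy-3-(3-methylbuta-1,2-dien-1-yl)benzaldehyde (not isolated) | CC(C)=C=Cc1cc(C=O)ccc1O | intermediate
9 | 2,2-dimethyl-2H-chromene-6-carbaldehyde | CC1(C)C=Cc2cc(C=O)ccc2O1 | intermediate
10 | 6-ethynyl-2,2-dimethyl-2H-chromene | C#Cc1ccc2c(c1)C=CC(C)(C)O2 | intermediate
11 | (E)-3-(2,2-dimethyl-2H-chromen-6-yl)-1-[2-hydroxy-4-(methoxymethoxy)-5-(3-methylbut-2-en-1-yl)phenyl]prop-2-en-1-one (not isolated) | CC(C)=CCc1cc(C(=O)/C=C/c2ccc3c(c2)C=CC(C)(C)O3)c(O)cc1OCOC | intermediate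
12 | (2S)-2-(2,2-dimethyl-2H-chromen-6-yl)-7-(methoxymethoxy)-6-(3-methylbut-2-en-1-yl)-2,3-dihydro-4H-chromen-4-one | CC(C)=CCc1cc2c(cc1OCOC)O[C@H](c1ccc3c(c1)C=CC(C)(C)O3)CC2=O | intermediate
13 | Dinklagin A, (2S)-2-(2,2-dimethyl-2H-chromen-6-yl)-7-hydroxy-6-(3-methylbut-2-en-1-yl)-2,3-dihydro-4H-chromen-4-one | CC(C)=CCc1cc2c(cc1O)O[C@H](c1ccc3c(c1)C=CC(C)(C)O3)CC2=O | target

**Step count and risks**

Total step count: 7. Longest linear sequence: 5 steps (steps 3, 4, 5, 6, 7).

Steps most likely to fail:

1. Step 6 (proposed new method). In the first stage the acyl group may be delivered to the internal alkyne carbon, giving a branched enone that would close to an isoflavanone, or rhodium may oligomerise the alkyne. In the second stage enantioface discrimination on the unactivated chalcone may be low, or the product may erode through reversible ring opening, which the electron-rich ring B favours. The fallback uses known chemistry, the enantioselective oxa-Michael cyclisation of a doubly activated chalcone, and leaves the alkyne aside. It sets out from 4 and 9. Aldol addition of the lithium enolate of allyl acetate (LiN(i-Pr)2, THF, −78 °C, in excess to allow for the phenol) to 4 should give allyl 3-hydroxy-3-[2-hydroxy-4-(methoxymethoxy)-5-(3-methylbut-2-en-1-yl)phenyl]propanoate F1. MnO2 in CH2Cl2 should oxidise the benzylic alcohol to allyl 3-[2-hydroxy-4-(methoxymethoxy)-5-(3-methylbut-2-en-1-yl)phenyl]-3-oxopropanoate F2. Knoevenagel condensation with 9 (piperidine, AcOH, toluene, 4 Å molecular sieves) should give allyl 3-(2,2-dimethyl-2H-chromen-6-yl)-2-[2-hydroxy-4-(methoxymethoxy)-5-(3-methylbut-2-en-1-yl)benzoyl]prop-2-enoate F3. The appropriate pseudo-enantiomer of the same thiourea (10 mol %, toluene, −25 °C) should close ring C to allyl (2S)-2-(2,2-dimethyl-2H-chromen-6-yl)-7-(methoxymethoxy)-6-(3-methylbut-2-en-1-yl)-4-oxo-3,4-dihydro-2H-chromene-3-carboxylate F4. Pd(PPh3)4 with morpholine in THF at rt should then remove the allyl ester with decarboxylation under neutral conditions. The fallback comes back to the route at 12.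

2. Step 7. Acid may add the freed 7-OH across the neighbouring prenyl double bond (closure to a dimethylchroman), or may racemise C2 through ring opening. The fallback replaces the acid-labile acetal by a fluoride-labile silyl ether from the start. It sets out from 1. TIPSCl and imidazole in CH2Cl2 should silylate the 4-OH selectively to give 5-bromo-2-hydroxy-4-[(triisopropylsilyl)oxy]benzaldehyde F5. Stille coupling with tributyl(3-methylbut-2-en-1-yl)stannane (Pd(PPh3)4, DMF, 90 °C, no hydroxide) should give 2-hydroxy-5-(3-methylbut-2-en-1-yl)-4-[(triisopropylsilyl)oxy]benzaldehyde F6. The conditions of step 6 with 10 should lead through (E)-3-(2,2-dimethyl-2H-chromen-6-yl)-1-[2-hydroxy-5-(3-methylbut-2-en-1-yl)-4-[(triisopropylsilyl)oxy]phenyl]prop-2-en-1-one F7, not isolated, to (2S)-2-(2,2-dimethyl-2H-chromen-6-yl)-6-(3-methylbut-2-en-1-yl)-7-[(triisopropylsilyl)oxy]-2,3-dihydro-4H-chromen-4-one F8. Tetrabutylammonium fluoride buffered with AcOH in THF at 0 °C should then cleave the silyl ether. The fallback comes back to the route at 13.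

3. Step 2. The allyl unit may couple at its tertiary terminus (reverse-prenyl isomer), and oxidative addition into the electron-rich phenoxide bromide may be slow enough for protodeboronation to compete. The fallback separates C–C coupling from the placing of the two methyl groups. It sets out from 2. Suzuki–Miyaura coupling with allylboronic acid pinacol ester (Pd(PPh3)4, CsF, THF, reflux), where no regiochemical question arises, should give 2-hydroxy-4-(methoxymethoxy)-5-(prop-2-en-1-yl)benzaldehyde F9. Olefin cross-metathesis with excess 2-methylbut-2-ene (second-generation Grubbs catalyst RuCl2(=CHPh)(PCy3)(H2IMes), CH2Cl2, 40 °C) should then convert the allyl into the prenyl group. The fallback comes back to the route at 4.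

**Further compounds**

F1 | step 6 | allyl 3-hydroxy-3-[2-hydroxy-4-(methoxymethoxy)-5-(3-methylbut-2-en-1-yl)phenyl]propanoate (racemic) | C=CCOC(=O)CC(O)c1cc(CC=C(C)C)c(OCOC)cc1O
F2 | step 6 | allyl 3-[2-hydroxy-4-(methoxymethoxy)-5-(3-methylbut-2-en-1-yl)phenyl]-3-oxopropanoate | C=CCOC(=O)CC(=O)c1cc(CC=C(C)C)c(OCOC)cc1O
F3 | step 6 | allyl 3-(2,2-dimethyl-2H-chromen-6-yl)-2-[2-hydroxy-4-(methoxymethoxy)-5-(3-methylbut-2-en-1-yl)benzoyl]prop-2-enoate (alkene geometry not fixed) | C=CCOC(=O)C(=Cc1ccc2c(c1)C=CC(C)(C)O2)C(=O)c1cc(CC=C(C)C)c(OCOC)cc1O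
F4 | step 6 | allyl (2S)-2-(2,2-dimethyl-2H-chromen-6-yl)-7-(methoxymethoxy)-6-(3-methylbut-2-en-1-yl)-4-oxo-3,4-dihydro-2H-chromene-3-carboxylate (C3 epimers and enol in equilibrium) | C=CCOC(=O)C1C(=O)c2cc(CC=C(C)C)c(OCOC)cc2O[C@@H]1c1ccc3c(c1)C=CC(C)(C)O3
F5 | step 7 | 5-bromo-2-hydroxy-4-[(triisopropylsilyl)oxy]benzaldehyde | O=Cc1cc(Br)c(O[Si](C(C)C)(C(C)C)C(C)C)cc1O
F6 | step 7 | 2-hydroxy-5-(3-methylbut-2-en-1-yl)-4-[(triisopropylsilyl)oxy]benzaldehyde | O=Cc1cc(CC=C(C)C)c(O[Si](C(C)C)(C(C)C)C(C)C)cc1O
F7 | step 7 | (E)-3-(2,2-dimethyl-2H-chromen-6-yl)-1-[2-hydroxy-5-(3-methylbut-2-en-1-yl)-4-[(triisopropylsilyl)oxy]phenyl]prop-2-en-1-one (not isolated) | CC(C)=CCc1cc(C(=O)/C=C/c2ccc3c(c2)C=CC(C)(C)O3)c(O)cc1O[Si](C(C)C)(C(C)C)C(C)C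
F8 | step 7 | (2S)-2-(2,2-dimethyl-2H-chromen-6-yl)-6-(3-methylbut-2-en-1-yl)-7-[(triisopropylsilyl)oxy]-2,3-dihydro-4H-chromen-4-one | CC(C)=CCc1cc2c(cc1O[Si](C(C)C)(C(C)C)C(C)C)O[C@H](c1ccc3c(c1)C=CC(C)(C)O3)CC2=O
F9 | step 2 | 2-hydroxy-4-(methoxymethoxy)-5-(prop-2-en-1-yl)benzaldehyde | O=Cc1cc(CC=C)c(OCOC)cc1O
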